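**Plan**

1. Locants: the decalin is numbered as naphthalene. C1 is the quaternary carbon with CH3 and CH2Ar, C2 is CH–CH3, C4a is the angular C–CH3, C5 is the CH with the propanoic chain, C6 carries the isopropylidene, C8a is the angular CH. Ring A = C4a–C5–C6–C7–C8–C8a; ring B = C1–C2–C3–C4–C4a–C8a.
2. Retrosynthetic cuts, in order: the arene oxygens (hydroquinone from an anisole); C2–CH3 (cuprate); C1–CH2Ar together with C8a–H (reductive benzylation); C1–C8a and C4–C4a (annulation of ring B with pent-1-en-3-one); C5–side chain (conjugate addition); last, ring A at C7–C8 and C5–C6.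
3. Enabling feature: in ring A the isopropylidene carbon C6 lies para to the fusion carbon C8a, and C8a can be carried as an enol-ether carbon next to the methyl-bearing C4a. Ring A is therefore the [4+2] adduct of a 2-silyloxy-3-methylbutadiene (C8=C8a–C4a=C5) and a 1,1-dimethylallene equivalent (C7=C6=CMe2), here an α-methylene-β-lactone that then loses CO2.
4. Forward order: ring A first (achiral), dehydrogenation to a dienone, side chain on C5, quaternary C4a, ring B by aldol closure, then C8a/C1, then C2, then deoxygenation and oxidation-level adjustments.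
5. Stereochemistry: C5 comes from one copper-catalysed asymmetric conjugate addition. C4a (anti Michael addition), C8a and C1 (Li/NH3 reductive benzylation) and C2 (axial cuprate addition) are relayed from it by substrate control.

Key step: step 4

Remark: the SMILES is read as a trans-fused decalin (8a-H anti to 4a-CH3) with 1-CH3 and the C5 chain syn to 4a-CH3 and 2-CH3 anti to 1-CH3 (syn to CH2Ar), i.e. (1S,2S,4aR,5S,8aR) in the locants above; compounds 1, 5, 10, 13 and 16 are taken as commercially available.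

**Route**

Step 1
Reactants: 1 2,3-dimethylbut-2-enoic acid
Product: 3 3-hydroxy-3-methyl-2-methylidenebutanoic acid, via hydroperoxide 2 (not isolated)
Conditions: O2, hν, tetraphenylporphyrin (cat.), CH2Cl2, 0 °C; then PPh3, 0 °C → rt
Reagents that add atoms: dioxygen, O=O
Why: Schenck ene reaction of singlet oxygen takes the hydrogen from the methyl group geminal to the carboxyl group, so the hydroperoxide ends on the tertiary carbon, and the phosphine then reduces the O–O bond.

Step 2
Reactants: 3 3-hydroxy-3-methyl-2-methylidenebutanoic acid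
Product: 4 4,4-dimethyl-3-methylideneoxetan-2-one
Conditions: PhSO2Cl, pyridine, 0 °C
Reagents that add atoms: none
Why: β-lactonisation of a β-hydroxy acid through the mixed carboxylic–sulfonic anhydride (carboxyl activation, so the tertiary C–O bond is not ionised).

Step 3
Reactants: 5 3-methylbut-3-en-2-one
Product: 6 tert-butyldimethyl[(3-methylbuta-1,3-dien-2-yl)oxy]silane
Conditions: TBSOTf, Et3N, CH2Cl2, 0 °C
Reagents that add atoms: tert-butyldimethylsilyl trifluoromethanesulfonate, CC(C)(C)[Si](C)(C)OS(=O)(=O)C(F)(F)F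
Why: soft enolisation and O-silylation of an enone whose only enolisable position is the methyl group gives the cross-conjugated 2-silyloxydiene.

Step 4
Reactants: 6 tert-butyldimethyl[(3-methylbuta-1,3-dien-2-yl)oxy]silane, 4 4,4-dimethyl-3-methylideneoxetan-2-one
Product: 8 tert-butyldimethyl{[2-methyl-4-(propan-2-ylidene)cyclohex-1-en-1-yl]oxy}silane, via spirolactone 7 (not isolated)
Conditions: 6 (2 equiv), BHT (cat.), toluene, sealed tube, 110 °C; then 150 °C (loss of CO2)
Reagents that add atoms: none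
Why: The electron-rich 2-silyloxydiene 6 and the strained, s-cis-locked α-methylene-β-lactone 4 combine in a concerted but asynchronous normal-demand [4+2] cycloaddition, and on further heating the spiro-β-lactone 7 extrudes CO2 by thermal [2+2] cycloreversion, so the lactone carbonyl is a traceless activating group and 4 a 1,1-dimethylallene equivalent. The closest known reaction types are Diels–Alder additions of α-methylene-β-lactones used as allene equivalents and the thermal decarboxylation of β-lactones to alkenes. Ring A is closed as a six-membered carbocycle by intermolecular [4+2] cycloaddition, suprafacial on both partners, the C7–C8 and C5–C6 bonds being formed together. The only stereocentre created, the spiro carbon C6 of 7, is racemic and is erased on loss of CO2, so 8 is achiral and no stereocontrol is needed. The step needs regioselectivity (lactone-bearing carbon para to the silyloxy carbon), which the 2-silyloxy group secures by making C8 the nucleophilic diene terminus that bonds to the methylene carbon of 4, while the alkene position is fixed by the site of CO2 loss. The cycloaddition has to precede decarboxylation of free 4, which is why the temperature is raised only after 4 is consumed.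

Step 5
Reactants: 8 tert-butyldimethyl{[2-methyl-4-(propan-2-ylidene)cyclohex-1-en-1-yl]oxy}silane
Product: 9 2-methyl-4-(propan-2-ylidene)cyclohex-2-en-1-one
Conditions: Pd(OAc)2 (1.05 equiv), MeCN, rt; product used directly
Reagents that add atoms: none
Why: Saegusa–Ito oxidation: the silyl enol ether gives a palladium(II) enolate, and β-hydride elimination toward C5 gives the enone conjugated with the isopropylidene group, the carbonyl position being fixed by the enol ether.

Step 6
Reactants: 9 2-methyl-4-(propan-2-ylidene)cyclohex-2-en-1-one, 10 (3-bromopropoxy)(tert-butyl)dimethylsilane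
Product: 12 tert-butyldimethyl(3-{(1R)-2-methyl-6-(propan-2-ylidene)-3-[(trimethylsilyl)oxy]cyclohex-2-en-1-yl}propoxy)silane, via magnesium enolate 11 (not isolated)
Conditions: 10, Mg, Et2O (Grignard reagent); Cu(OTf)2 (5 mol %), chiral imidazolinium NHC precursor (6 mol %, enantiomer chosen to give (R)-12), 9, Et2O, −30 °C; then TMSCl, Et3N, HMPA, −30 °C → rt
Reagents that add atoms: chlorotrimethylsilane, C[Si](C)(C)Cl
Why: copper-catalysed asymmetric conjugate addition of a Grignard reagent to an α-methyl cyclic enone with silyl trapping of the magnesium enolate: the chiral ligand selects the enone face and so sets C5, 1,4-addition is preferred to 1,6-addition because the δ-carbon is fully substituted, and TMSCl fixes the enolate regiochemistry at C8a/C4a.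

Step 7
Reactants: 12 tert-butyldimethyl(3-{(1R)-2-methyl-6-(propan-2-ylidene)-3-[(trimethylsilyl)oxy]cyclohex-2-en-1-yl}propoxy)silane, 13 pent-1-en-3-one
Product: 14 (2S,3R)-3-{3-[(tert-butyldimethylsilyl)oxy]propyl}-2-methyl-2-(3-oxopentyl)-4-(propan-2-ylidene)cyclohexan-1-one
Conditions: Sc(OTf)3 (10 mol %), CH2Cl2, −78 → −20 °C; then aqueous citric acid, rt
Reagents that add atoms: none
Why: Mukaiyama–Michael addition: the C5 side chain, held pseudo-axial by allylic strain with the C4a methyl and the isopropylidene group, shields one face, so the enone adds to C4a anti to it and the new quaternary centre has CH3 cis to the C5 chain.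

Step 8
Reactants: 14 (2S,3R)-3-{3-[(tert-butyldimethylsilyl)oxy]propyl}-2-methyl-2-(3-oxopentyl)-4-(propan-2-ylidene)cyclohexan-1-one
Product: 15 (4aS,5R)-5-{3-[(tert-butyldimethylsilyl)oxy]propyl}-1,4a-dimethyl-6-(propan-2-ylidene)-4,4a,5,6,7,8-hexahydronaphthalen-2(3H)-one
Conditions: NaOMe, MeOH, 50 °C
Reagents that add atoms: none
Why: intramolecular aldol condensation (second stage of a Robinson annulation): the CH2 of the ethyl ketone attacks the ring ketone and dehydration gives the six-membered enone of ring B without touching a stereocentre.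

Step 9
Reactants: 16 2-methoxy-1,3-dimethylbenzene
Product: 17 1-(bromomethyl)-2-methoxy-3-methylbenzene
Conditions: NBS (1.0 equiv), AIBN (cat.), PhCF3, 85 °C
Reagents that add atoms: N-bromosuccinimide, O=C1CCC(=O)N1Br
Why: Wohl–Ziegler radical bromination of one benzylic methyl group, limited to monobromination by stoichiometry; radical conditions avoid ring bromination.

Step 10
Reactants: 15 (4aS,5R)-5-{3-[(tert-butyldimethylsilyl)oxy]propyl}-1,4a-dimethyl-6-(propan-2-ylidene)-4,4a,5,6,7,8-hexahydronaphthalen-2(3H)-one, 17 1-(bromomethyl)-2-methoxy-3-methylbenzene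
Product: 19 trans-fused 5-{3-[(tert-butyldimethylsilyl)oxy]propyl}-1-[(2-methoxy-3-methylphenyl)methyl]-1,4a-dimethyl-6-(propan-2-ylidene)octahydronaphthalen-2(1H)-one (8a-H anti, 1-CH3 and C5 chain syn to 4a-CH3), via lithium enolate 18 (not isolated)
Conditions: Li (2.2 equiv), liquid NH3/THF, −78 °C; then 17, THF, −78 → −33 °C; NH4Cl
Reagents that add atoms: none
Why: Stork reductive alkylation: Li/NH3 reduces the enone with axial protonation at C8a (trans-decalin) to a regiodefined lithium enolate, which is benzylated at C1 from the face opposite the C4a methyl (avoiding a 1,3-diaxial clash), leaving the C1 methyl syn to the C4a methyl.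

Step 11
Reactants: 19 trans-fused C2 ketone (as above)
Product: 21 the 3,4-didehydro derivative of 19 (C2 ketone, C3=C4), via silyl enol ether 20 (not isolated)
Conditions: LDA, THF, −78 °C, then TMSCl; Pd(OAc)2 (1.1 equiv), MeCN, rt
Reagents that add atoms: none
Why: Saegusa–Ito oxidation of the only possible enolate (C3, since C1 is quaternary) installs the C3=C4 double bond.

Step 12
Reactants: 21 enone (C2 ketone, C3=C4)
Product: 22 the 3,4-epoxide of 21 (oxygen anti to 4a-CH3)
Conditions: 30% H2O2, aqueous NaOH, MeOH, 0 °C → rt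
Reagents that add atoms: hydrogen peroxide, OO
Why: Weitz–Scheffer nucleophilic epoxidation is specific for the electron-poor enone double bond and leaves the isopropylidene group untouched; hydroperoxide attacks C4 anti to the C4a methyl (this configuration is lost again in step 14).

Step 13
Reactants: 22 3,4-epoxy C2 ketone
Product: 24 allylic alcohol (4-OH anti to 4a-CH3, C2=C3, no C2 oxygen), via epoxy hydrazone 23 (not isolated)
Conditions: N2H4·H2O, AcOH (cat.), MeOH, 0 °C → rt
Reagents that add atoms: none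
Why: Wharton transposition: the epoxy hydrazone fragments with loss of N2, moving the oxygen from C2 to C4 and the alkene to C2=C3.

Step 14
Reactants: 24 allylic alcohol
Product: 25 transposed enone (C4 ketone, C2=C3)
Conditions: Dess–Martin periodinane, NaHCO3, CH2Cl2, 0 °C → rt
Reagents that add atoms: none
Why: Dess–Martin oxidation of the secondary allylic alcohol gives the enone without touching the tetrasubstituted alkene, the silyl ether or the arene.

Step 15
Reactants: 25 enone (C4 ketone, C2=C3)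
Product: 26 C4 ketone with 2-CH3 anti to 1-CH3 (syn to CH2Ar)
Conditions: Me2CuLi (from CuI and MeLi), Et2O, −40 → 0 °C; aqueous NH4Cl
Reagents that add atoms: lithium dimethylcuprate, [Li+].C[Cu-]C
Why: Gilman cuprate 1,4-addition: stereoelectronically preferred axial attack at C2 on the face opposite the axial C1 methyl places the new methyl trans to the C1 methyl and cis to the benzylic group.

Step 16
Reactants: 26 C4 ketone silyl ether
Product: 27 keto acid (C4 ketone, propanoic acid chain on C5)
Conditions: Jones reagent (CrO3, H2SO4, H2O), acetone, 0 °C → rt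
Reagents that add atoms: water, O
Why: Jones oxidation: the acidic medium cleaves the primary silyl ether and the liberated alcohol is oxidised through the aldehyde hydrate to the carboxylic acid, while ketone, tetrasubstituted alkene and anisole are inert.

Step 17
Reactants: 27 keto acid
Product: 29 3-[(1S,2S,4aR,5S,8aR)-1-[(2-methoxy-3-methylphenyl)methyl]-1,2,4a-trimethyl-6-(propan-2-ylidene)decahydronaphthalen-5-yl]propanoic acid, via hydrazone 28 (not isolated)
Conditions: N2H4·H2O, KOH, diethylene glycol, 130 °C, then 200 °C with removal of water; aqueous HCl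
Reagents that add atoms: none
Why: Wolff–Kishner reduction (Huang-Minlon procedure) removes the C4 carbonyl, which served only to direct the C2 methylation; C4a is quaternary and C2 is β to the carbonyl, so nothing can epimerise.

Step 18
Reactants: 29 methoxyarene acid
Product: 30 3-[(1S,2S,4aR,5S,8aR)-1-[(2-hydroxy-3-methylphenyl)methyl]-1,2,4a-trimethyl-6-(propan-2-ylidene)decahydronaphthalen-5-yl]propanoic acid
Conditions: NaSEt, DMF, 130 °C; aqueous HCl
Reagents that add atoms: none
Why: nucleophilic (SN2) O-demethylation of the aryl methyl ether by ethanethiolate, compatible with the alkene and the carboxylate.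

Step 19
Reactants: 30 phenol acid
Product: 32 3-[(1S,2S,4aR,5S,8aR)-1-[(2,5-dihydroxy-3-methylphenyl)methyl]-1,2,4a-trimethyl-6-(propan-2-ylidene)decahydronaphthalen-5-yl]propanoic acid (target), via quinone 31 (not isolated)
Conditions: Fremy's salt (2.2 equiv), KH2PO4, H2O/acetone, rt; then Na2S2O4, H2O/EtOAc, rt
Reagents that add atoms: potassium nitrosodisulfonate (Fremy's salt), [K+].[K+].[O]N(S(=O)(=O)[O-])S(=O)(=O)[O-]
Why: Teuber oxidation of the 2,6-dialkylphenol gives the para-quinone (only the para position is free), and dithionite reduces it to the hydroquinone.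

**Compound list**

1 | 2,3-dimethylbut-2-enoic acid | CC(C)=C(C)C(=O)O | starting material
2 | 3-hydroperoxy-3-methyl-2-methylidenebutanoic acid | C=C(C(=O)O)C(C)(C)OO | intermediate
3 | 3-hydroxy-3-methyl-2-methylidenebutanoic acid | C=C(C(=O)O)C(C)(C)O | intermediate
4 | 4,4-dimethyl-3-methylideneoxetan-2-one | C=C1C(=O)OC1(C)C | intermediate
5 | 3-methylbut-3-en-2-one | CC(=O)C(C)=C | starting material
6 | tert-butyldimethyl[(3-methylbuta-1,3-dien-2-yl)oxy]silane | C=C(C)C(=C)O[Si](C)(C)C(C)(C)C | intermediate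
7 | 7-[(tert-butyldimethylsilyl)oxy]-3,3,6-trimethyl-2-oxaspiro[3.5]non-6-en-1-one (racemic) | CC1=C(O[Si](C)(C)C(C)(C)C)CCC2(C1)C(=O)OC2(C)C | intermediate
8 | tert-butyldimethyl{[2-methyl-4-(propan-2-ylidene)cyclohex-1-en-1-yl]oxy}silane | CC1=C(O[Si](C)(C)C(C)(C)C)CCC(C1)=C(C)C | intermediate
9 | 2-methyl-4-(propan-2-ylidene)cyclohex-2-en-1-one | CC1=CC(=C(C)C)CCC1=O | intermediate
10 | (3-bromopropoxy)(tert-butyl)dimethylsilane | BrCCCO[Si](C)(C)C(C)(C)C | starting material
11 | bromomagnesium enolate (C1–O–MgBr, C1=C2) of (3R)-3-{3-[(tert-butyldimethylsilyl)oxy]propyl}-2-methyl-4-(propan-2-ylidene)cyclohexan-1-one | CC(C)=C1CCC(O[Mg]Br)=C(C)[C@@H]1CCCO[Si](C)(C)C(C)(C)C | intermediate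
12 | tert-butyldimethyl(3-{(1R)-2-methyl-6-(propan-2-ylidene)-3-[(trimethylsilyl)oxy]cyclohex-2-en-1-yl}propoxy)silane | CC(C)=C1CCC(O[Si](C)(C)C)=C(C)[C@@H]1CCCO[Si](C)(C)C(C)(C)C | intermediate
13 | pent-1-en-3-one | C=CC(=O)CC | starting material
14 | (2S,3R)-3-{3-[(tert-butyldimethylsilyl)oxy]propyl}-2-methyl-2-(3-oxopentyl)-4-(propan-2-ylidene)cyclohexan-1-one | CC(C)=C1CCC(=O)[C@@](C)(CCC(=O)CC)[C@@H]1CCCO[Si](C)(C)C(C)(C)C | intermediate
15 | (4aS,5R)-5-{3-[(tert-butyldimethylsilyl)oxy]propyl}-1,4a-dimethyl-6-(propan-2-ylidene)-4,4a,5,6,7,8-hexahydronaphthalen-2(3H)-one | CC(C)=C1CCC2=C(C)C(=O)CC[C@@]2(C)[C@@H]1CCCO[Si](C)(C)C(C)(C)C | intermediate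
16 | 2-methoxy-1,3-dimethylbenzene (2,6-dimethylanisole) | COc1c(C)cccc1C | starting material
17 | 1-(bromomethyl)-2-methoxy-3-methylbenzene | COc1c(C)cccc1CBr | intermediate
18 | lithium enolate (C2–O–Li, C1=C2) of the trans-fused 5-{3-[(tert-butyldimethylsilyl)oxy]propyl}-1,4a-dimethyl-6-(propan-2-ylidene)octahydronaphthalen-2(1H)-one | CC(C)=C1CC[C@H]2[C@@](C)(CCC(O[Li])=C2C)[C@@H]1CCCO[Si](C)(C)C(C)(C)C | intermediate
19 | trans-fused 5-{3-[(tert-butyldimethylsilyl)oxy]propyl}-1-[(2-methoxy-3-methylphenyl)methyl]-1,4a-dimethyl-6-(propan-2-ylidene)octahydronaphthalen-2(1H)-one (8a-H anti, 1-CH3 and C5 chain syn to 4a-CH3) | CC(C)=C1CC[C@H]2[C@@](C)(CCC(=O)[C@]2(C)Cc2cccc(C)c2OC)[C@@H]1CCCO[Si](C)(C)C(C)(C)C | intermediate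
20 | C2 trimethylsilyl enol ether of 19 (C2=C3) | CC(C)=C1CC[C@H]2[C@@](C)(CC=C(O[Si](C)(C)C)[C@]2(C)Cc2cccc(C)c2OC)[C@@H]1CCCO[Si](C)(C)C(C)(C)C | intermediate
21 | 3,4-didehydro derivative of 19 (C2 ketone, C3=C4) | CC(C)=C1CC[C@H]2[C@@](C)(C=CC(=O)[C@]2(C)Cc2cccc(C)c2OC)[C@@H]1CCCO[Si](C)(C)C(C)(C)C | intermediate
22 | 3,4-epoxide of 21 (C2 ketone, oxygen anti to 4a-CH3) | CC(C)=C1CC[C@H]2[C@@](C)([C@@H]3O[C@@H]3C(=O)[C@]2(C)Cc2cccc(C)c2OC)[C@@H]1CCCO[Si](C)(C)C(C)(C)C | intermediate
23 | C2 hydrazone of 22 | CC(C)=C1CC[C@H]2[C@@](C)([C@@H]3O[C@@H]3C(=NN)[C@]2(C)Cc2cccc(C)c2OC)[C@@H]1CCCO[Si](C)(C)C(C)(C)C | intermediate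
24 | allylic alcohol: 4-hydroxy (anti to 4a-CH3), C2=C3, otherwise as 19 without the C2 oxygen | CC(C)=C1CC[C@H]2[C@@](C)([C@H](O)C=C[C@]2(C)Cc2cccc(C)c2OC)[C@@H]1CCCO[Si](C)(C)C(C)(C)C | intermediate
25 | transposed enone: C4 ketone, C2=C3 | CC(C)=C1CC[C@H]2[C@@](C)(C(=O)C=C[C@]2(C)Cc2cccc(C)c2OC)[C@@H]1CCCO[Si](C)(C)C(C)(C)C | intermediate
26 | C4 ketone with 1,2,4a-trimethyl groups (2-CH3 anti to 1-CH3), silyl ether side chain | CC(C)=C1CC[C@H]2[C@@](C)(C(=O)C[C@H](C)[C@]2(C)Cc2cccc(C)c2OC)[C@@H]1CCCO[Si](C)(C)C(C)(C)C | intermediate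
27 | 3-{1-[(2-methoxy-3-methylphenyl)methyl]-1,2,4a-trimethyl-4-oxo-6-(propan-2-ylidene)decahydronaphthalen-5-yl}propanoic acid (configuration as 26) | CC(C)=C1CC[C@H]2[C@@](C)(C(=O)C[C@H](C)[C@]2(C)Cc2cccc(C)c2OC)[C@@H]1CCC(=O)O | intermediate
28 | C4 hydrazone of 27 | CC(C)=C1CC[C@H]2[C@@](C)(C(=NN)C[C@H](C)[C@]2(C)Cc2cccc(C)c2OC)[C@@H]1CCC(=O)O | intermediate
29 | 3-[(1S,2S,4aR,5S,8aR)-1-[(2-methoxy-3-methylphenyl)methyl]-1,2,4a-trimethyl-6-(propan-2-ylidene)decahydronaphthalen-5-yl]propanoic acid | CC(C)=C1CC[C@H]2[C@@](C)(CC[C@H](C)[C@]2(C)Cc2cccc(C)c2OC)[C@@H]1CCC(=O)O | intermediate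
30 | 3-[(1S,2S,4aR,5S,8aR)-1-[(2-hydroxy-3-methylphenyl)methyl]-1,2,4a-trimethyl-6-(propan-2-ylidene)decahydronaphthalen-5-yl]propanoic acid | CC(C)=C1CC[C@H]2[C@@](C)(CC[C@H](C)[C@]2(C)Cc2cccc(C)c2O)[C@@H]1CCC(=O)O | intermediate
31 | 3-[(1S,2S,4aR,5S,8aR)-1,2,4a-trimethyl-1-[(5-methyl-3,6-dioxocyclohexa-1,4-dien-1-yl)methyl]-6-(propan-2-ylidene)decahydronaphthalen-5-yl]propanoic acid | CC(C)=C1CC[C@H]2[C@@](C)(CC[C@H](C)[C@]2(C)CC2=CC(=O)C=C(C)C2=O)[C@@H]1CCC(=O)O | intermediate
32 | 3-[(1S,2S,4aR,5S,8aR)-1-[(2,5-dihydroxy-3-methylphenyl)methyl]-1,2,4a-trimethyl-6-(propan-2-ylidene)decahydronaphthalen-5-yl]propanoic acid | CC(C)=C1CC[C@H]2[C@@](C)(CC[C@H](C)[C@]2(C)Cc2cc(O)cc(C)c2O)[C@@H]1CCC(=O)O | target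

**Step count and risks**

Total step count: 19. Longest linear sequence: 17 steps (steps 1, 2, 4–8, 10–19).

Steps most likely to fail:

1. Step 6. The dienone 9 may suffer 1,6-addition at the isopropylidene terminus or isomerise to its aromatic phenol tautomer, and the chiral copper complex may discriminate the enone faces incompletely. The fallback sets out from 10 and comes back at 14; it puts the side chain on the diene and sets the stereocentre in an enantioselective Diels–Alder reaction instead. The Grignard reagent of 10 is formylated with DMF to 4-[(tert-butyldimethylsilyl)oxy]butanal F1. Wittig olefination with 3-(triphenylphosphoranylidene)butan-2-one should give (3E)-7-[(tert-butyldimethylsilyl)oxy]-3-methylhept-3-en-2-one F2, and TIPSOTf/Et3N the 2-silyloxydiene tert-butyldimethyl({(4E)-5-methyl-6-[(triisopropylsilyl)oxy]hepta-4,6-dien-1-yl}oxy)silane F3. Cycloaddition with 2-bromoacrolein under a chiral oxazaborolidinium (protonated CBS-type) Lewis acid at −78 °C should give 1-bromo-2-{3-[(tert-butyldimethylsilyl)oxy]propyl}-3-methyl-4-[(triisopropylsilyl)oxy]cyclohex-3-ene-1-carbaldehyde F4, with the side-chain carbon set by the catalyst. MeMgBr gives the 1-(1-hydroxyethyl) bromide F5, Dess–Martin oxidation the 1-acetyl bromide F6, MeMgBr/CeCl3 the tertiary bromohydrin F7, and zinc-mediated reductive elimination the isopropylidene triisopropylsilyl enol ether F8. TiCl4-mediated Mukaiyama–Michael addition of F8 to 13 returns to 14.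

2. Step 4. Lactone 4 may lose CO2 or polymerise faster than it undergoes cycloaddition. The fallback sets out from 6 and comes back at 8. Diels–Alder reaction of 6 with 3-(trimethylsilyl)but-3-en-2-one should give 1-{4-[(tert-butyldimethylsilyl)oxy]-3-methyl-1-(trimethylsilyl)cyclohex-3-en-1-yl}ethan-1-one F9. MeLi/CeCl3 gives the β-hydroxysilane 2-{4-[(tert-butyldimethylsilyl)oxy]-3-methyl-1-(trimethylsilyl)cyclohex-3-en-1-yl}propan-2-ol F10, and KH-induced syn Peterson elimination gives 8 with the same regiospecific isopropylidene.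

3. Step 17. Hydrazone formation at the hindered C4 ketone (next to quaternary C4a) may be incomplete, and the forcing conditions may cause decomposition. The fallback sets out from 26 and comes back at 29. KHMDS/PhNTf2 gives the C4 enol triflate of 26 F11, palladium-catalysed formate reduction gives the C3=C4 alkene F12, and diimide (TsNHNH2, NaOAc) saturates only this disubstituted ring alkene to give the deoxygenated silyl ether F13. Jones oxidation as in step 16 then gives 29.

Further compounds
F1 | step 6 | 4-[(tert-butyldimethylsilyl)oxy]butanal | O=CCCCO[Si](C)(C)C(C)(C)C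
F2 | step 6 | (3E)-7-[(tert-butyldimethylsilyl)oxy]-3-methylhept-3-en-2-one | CC(=O)/C(C)=C/CCCO[Si](C)(C)C(C)(C)C
F3 | step 6 | tert-butyldimethyl({(4E)-5-methyl-6-[(triisopropylsilyl)oxy]hepta-4,6-dien-1-yl}oxy)silane | C=C(O[Si](C(C)C)(C(C)C)C(C)C)/C(C)=C/CCCO[Si](C)(C)C(C)(C)C
F4 | step 6 | 1-bromo-2-{3-[(tert-butyldimethylsilyl)oxy]propyl}-3-methyl-4-[(triisopropylsilyl)oxy]cyclohex-3-ene-1-carbaldehyde (side-chain carbon configured as in 12) | O=CC1(Br)CCC(O[Si](C(C)C)(C(C)C)C(C)C)=C(C)[C@@H]1CCCO[Si](C)(C)C(C)(C)C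
F5 | step 6 | 1-(1-hydroxyethyl) analogue of F4 | CC(O)C1(Br)CCC(O[Si](C(C)C)(C(C)C)C(C)C)=C(C)[C@@H]1CCCO[Si](C)(C)C(C)(C)C
F6 | step 6 | 1-acetyl analogue of F4 | CC(=O)C1(Br)CCC(O[Si](C(C)C)(C(C)C)C(C)C)=C(C)[C@@H]1CCCO[Si](C)(C)C(C)(C)C
F7 | step 6 | 1-(2-hydroxypropan-2-yl) analogue of F4 | CC(C)(O)C1(Br)CCC(O[Si](C(C)C)(C(C)C)C(C)C)=C(C)[C@@H]1CCCO[Si](C)(C)C(C)(C)C
F8 | step 6 | tert-butyldimethyl(3-{(1R)-2-methyl-6-(propan-2-ylidene)-3-[(triisopropylsilyl)oxy]cyclohex-2-en-1-yl}propoxy)silane | CC(C)=C1CCC(O[Si](C(C)C)(C(C)C)C(C)C)=C(C)[C@@H]1CCCO[Si](C)(C)C(C)(C)C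
F9 | step 4 | 1-{4-[(tert-butyldimethylsilyl)oxy]-3-methyl-1-(trimethylsilyl)cyclohex-3-en-1-yl}ethan-1-one | CC(=O)C1([Si](C)(C)C)CCC(O[Si](C)(C)C(C)(C)C)=C(C)C1
F10 | step 4 | 2-{4-[(tert-butyldimethylsilyl)oxy]-3-methyl-1-(trimethylsilyl)cyclohex-3-en-1-yl}propan-2-ol | CC(C)(O)C1([Si](C)(C)C)CCC(O[Si](C)(C)C(C)(C)C)=C(C)C1
F11 | step 17 | C4 enol triflate of 26 (C3=C4) | CC(C)=C1CC[C@H]2[C@@](C)(C(OS(=O)(=O)C(F)(F)F)=C[C@H](C)[C@]2(C)Cc2cccc(C)c2OC)[C@@H]1CCCO[Si](C)(C)C(C)(C)C
F12 | step 17 | C3=C4 alkene from F11 (no C4 oxygen) | CC(C)=C1CC[C@H]2[C@@](C)(C=C[C@H](C)[C@]2(C)Cc2cccc(C)c2OC)[C@@H]1CCCO[Si](C)(C)C(C)(C)C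
F13 | step 17 | tert-butyldimethylsilyl ether of the primary alcohol corresponding to 29 | CC(C)=C1CC[C@H]2[C@@](C)(CC[C@H](C)[C@]2(C)Cc2cccc(C)c2OC)[C@@H]1CCCO[Si](C)(C)C(C)(C)C
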